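All runs were computed for an exercise; scatter was added.

Elm stopped early.

| flask | left-handed substrate | right-handed substrate | partner | free catalyst | remark | time |
|---|---|---|---|---|---|---|
| elm | 0.31 M | 0.31 M | 2 equiv | 0.69 mol% | run made earlier |  |
| alder | 0.31 M | 0.31 M | 4.5 equiv | 0.69 mol% | run made earlier |  |
| cedar | 0.31 M | 0.31 M | 3 equiv | 1 mol% | run made earlier |  |
| flask | 0.31 M | 0.31 M | 3.00 equiv | 0.69 mol% |  | 12 d |

| run | time / d | left-handed product / % | left-handed substrate / % |
|---|---|---|---|
| elm | 0.833 | 5.3 | 45.1 |
| elm | 1.67 | 6.2 | 45.6 |
| elm | 2.50 | 5.8 | 46.1 |
| elm | 5.00 | 5.9 | 45.7 |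
| elm | 10.0 | 5.6 | 45.3 |
| alder | 0.833 | 11.3 | 41.3 |
| alder | 2.50 | 11.6 | 41.5 |
| alder | 4.00 | 11.6 | 41.5 |
| alder | 6.00 | 11.6 | 41.6 |
| alder | 10.0 | 12.0 | 41.7 |
| cedar | 2.08 | 10.6 | 42.3 |
| cedar | 4.00 | 10.5 | 42.2 |
| cedar | 6.00 | 10.8 | 42.3 |
| cedar | 8.00 | 10.3 | 41.9 |
| cedar | 10.0 | 10.5 | 42.7 |

(readings scatter by 0.3 percentage points)

- free catalyst is single-handed; left-handed substrate and right-handed substrate are mirror images of each other, charged as a racemate, each of them at the stated concentration
- steps under discussion: partner + free catalyst + left-handed substrate -> free catalyst + left-handed product; partner + free catalyst + right-handed substrate -> free catalyst + right-handed product; left-handed substrate <-> right-handed substrate; partner -> decomposed reagent; partner + free catalyst -> spent catalyst A; 2 free catalyst -> spent catalyst B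
- the reaction counts as stopped when no species that holds the left-handed substrate and right-handed substrate together changes by six tenths of a point or more over the second half of the time

1. which holds at 12 d: what has brought the reaction to rest, or that it has not come to rest (all of the left-handed substrate has reacted / the partner has run out first / forward and back rates have come level / it is still moving)
2. amount of left-handed product at 12 d, in percent of the left-handed substrate and right-handed substrate together charged

I ran elm in slow motion. It began with the racemate, partner at 2 equiv and free catalyst. The fast stretch lay before the first reading, since left-handed product already read 5.3 % at 0.833 d. Through the middle it showed no trend against a scatter of 0.3 percentage points. At the end, at 10.0 d, it read 5.6 %, with left-handed substrate still at 45.3 %, so the substrate had not stopped it.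

Alder, with the same catalyst and more partner, levelled at about twice elm's reading, so I followed the partner charge. I defined the partner yield, the fraction of charged partner that ended as left-handed product. Readings count both substrates and equivalents count one, hence the factor 2. I replaced each curve by the mean of its 5 readings, which carries an error near 0.00134:

partner yield = 2 × mean reading / equivalents

elm: 0.0576

alder: 0.0516

Alder's yield is smaller, so I interpolated to 3.00 equiv. Cedar read higher on more catalyst, so I kept to elm and alder, which share the flask's 0.69 mol%:

flask: 0.0552

left-handed product = 0.0552 × 3.00 / 2 = 8.28 %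

I expected the flask at rest by 12 d, stopped by the loss of its partner.

The forecast said the partner has run out first and 8.2 %, citing “partner decomposing quickly”.

The flask gave the partner has run out first and 8.25 %.

    partner + free catalyst + left-handed substrate → free catalyst + left-handed product (k = 0.0170 M⁻² s⁻¹)
    partner + free catalyst + right-handed substrate → free catalyst + right-handed product (k = 0.00778 M⁻² s⁻¹)
    left-handed substrate ⇌ right-handed substrate (k = 1.34 × 10⁻⁵ s⁻¹)
    partner → decomposed reagent (k = 1.22 × 10⁻⁴ s⁻¹)
    partner + free catalyst → spent catalyst A (k = 1.86 × 10⁻⁵ M⁻¹ s⁻¹)
    2 free catalyst → spent catalyst B (k = 0.0139 M⁻¹ s⁻¹)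

Partner stood at 0 % of its charge at 12.0 d, with 88 % of the charged left-handed substrate still there, and the flask's partner yield came to 0.0550. The largest single effect was the decomposition of partner, which at the start used partner 11 times as fast as the left-handed step. Without it, conversion of both substrates went from 12.2 % to 43.3 %, which is 35 % of what was missing. Carried to a neighbour flask with 1.20 equiv of partner, the yield 0.0552 gives 3.31 %, and that flask held 3.55 %.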